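**Retrosynthesis**
- The (E,E,E)-triene is disconnected last, by a Heck coupling of a terminal alkene with (1E,3E)-1-iodohexa-1,3-diene, so the polyene never sees Lewis acid or peroxide chemistry.
- The C3–CH2CO2H bond comes from a Lewis-acid-generated 1,2-dioxolan-3-ylium (peroxycarbenium) ion trapped by a silyl ketene acetal, starting from a 3-hydroxy-1,2-dioxolane (peroxyhemiketal).
- The only ring, and the C5 peroxide stereocentre, are made in one pot by an organocatalytic peroxy-Michael/hemiketalisation of a β-methyl-β-alkyl methyl enone with H2O2.
- The enone comes from a Horner–Wadsworth–Emmons (HWE) olefination of a methyl ketone, which is made from 10-undecenoic acid.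

**Structure check and assumptions**
- The target is (3R,5R), with the two methyls cis and the chain and CH2CO2H cis on the other face.
- I assume the quinine/quinidine-type catalyst series is chosen to give the (5R) peroxide centre.
- I assume the C3 hemiketal epimers interconvert and that step 4 gives a mixture of C3 epimers, from which the cis-(3R,5R) isomer is isolated.

---

**Step 1**
Reactants: 1 (10-undecenoic acid); 2 (methyllithium)
Product: 3 (dodec-11-en-2-one)
Conditions: MeLi (2.5 equiv), Et2O, 0 °C to rt; then TMSCl quench and aqueous H3O+
Reagents that add atoms: MeLi, C[Li] (leaves the CH3 of the ketone)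
Why: The first equivalent deprotonates the acid and the second adds to the carboxylate to give a dianion that collapses to the methyl ketone on quench (carboxylic acid to methyl ketone with 2 MeLi). The terminal alkene is untouched.

**Step 2**
Reactants: 3 (dodec-11-en-2-one); 4 (dimethyl (2-oxopropyl)phosphonate)
Product: 5 ((E)-4-methyltetradeca-3,13-dien-2-one)
Conditions: 4 and NaH (pre-formed anion), THF, 0 °C; add 3, then 40–60 °C; chromatographic removal of the minor Z isomer
Reagents that add atoms: phosphonate 4, COP(=O)(OC)CC(C)=O (leaves the =CH–C(O)CH3 unit)
Why: HWE olefination of a ketone with a β-ketophosphonate gives the β,β-disubstituted enone with E as the major isomer. The weakly basic phosphonate anion limits aldol side reactions.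

**Step 3**
Reactants: 5 (enone); 6 (hydrogen peroxide)
Product: 7 ((5R)-5-(dec-9-en-1-yl)-3,5-dimethyl-1,2-dioxolan-3-ol, mixture of C3 epimers)
Conditions: 30% aq. H2O2 (5 equiv), 9-amino-9-deoxy-epi-quinine·2TFA (20 mol%), toluene, 25 °C, 2–3 d
Reagents that add atoms: H2O2, OO (becomes the ring O–O and the hemiketal OH)
Why: Iminium-catalysed asymmetric peroxy-Michael addition of H2O2 to the β-carbon sets the tertiary peroxide stereocentre C5 (R) by facial shielding from the chiral amine. The resulting γ-hydroperoxy ketone closes 5-exo onto the carbonyl to form the peroxyhemiketal, which traps the adduct and forms the only ring. The terminal alkene survives.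

**Step 4**
Reactants: 7 (hemiketal); 8 (1,1-bis(trimethylsilyloxy)ethene, the bis-TMS ketene acetal of acetic acid)
Product: 9 (2-[(3R,5R)-5-(dec-9-en-1-yl)-3,5-dimethyl-1,2-dioxolan-3-yl]acetic acid)
Conditions: TMSOTf (0.3 equiv), CH2Cl2, –78 °C; then aqueous NaHSO4 work-up; separate the C3 epimers by silica or HPLC
Reagents that add atoms: ketene acetal 8, C=C(O[Si](C)(C)C)O[Si](C)(C)C (leaves CH2CO2H after silyl ester hydrolysis)
Why: TMSOTf ionises the hemiketal to the cyclic peroxycarbenium ion, which a silyl ketene acetal traps in a Mukaiyama-type addition, forming the C3 quaternary centre. Selectivity comes only from weak 1,3-induction by C5, so both C3 epimers form and the cis-(3R,5R) one is isolated. Only C3–OH is cleaved, so O–O and the C5 centre are retained, and the bis-silyl acetal gives the free acid directly, avoiding base-labile β-peroxy ester saponification.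

**Step 5** (independent branch making the coupling partner)
Reactants: 10 ((E)-pent-2-enal); 11 (iodoform)
Product: 12 ((1E,3E)-1-iodohexa-1,3-diene)
Conditions: CHI3, CrCl2 (6 equiv), THF/dioxane, 0 °C to rt, dark
Reagents that add atoms: CHI3, IC(I)I (leaves the =CHI carbon and iodine)
Why: Takai–Hiyama olefination converts the aldehyde to the (E)-vinyl iodide and leaves the existing E alkene intact.

**Step 6**
Reactants: 9 (terminal-alkene acid); 12 (dienyl iodide)
Product: 13 (target)
Conditions: Pd(OAc)2 (5 mol%), Bu4NCl, NaHCO3, DMF, 25–40 °C (Jeffery Heck)
Reagents that add atoms: none beyond reactant 12 (the dienyl iodide coupling partner)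
Why: Heck coupling of the unactivated terminal alkene with the (E)-dienyl iodide gives the linear (E)-alkene. Vinyl geometry is retained, so the triene is E,E,E. No stereocentre is touched, and the carboxylate and dialkyl peroxide are inert at mild temperature.

---

**Compound list**

1 | 10-undecenoic acid | C=CCCCCCCCCC(=O)O | starting material
2 | methyllithium | C[Li] | starting material
3 | dodec-11-en-2-one | CC(=O)CCCCCCCCC=C | intermediate
4 | dimethyl (2-oxopropyl)phosphonate | COP(=O)(OC)CC(C)=O | starting material
5 | (E)-4-methyltetradeca-3,13-dien-2-one | CC(=O)/C=C(\C)CCCCCCCCC=C | intermediate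
6 | hydrogen peroxide | OO | starting material
7 | (5R)-5-(dec-9-en-1-yl)-3,5-dimethyl-1,2-dioxolan-3-ol (C3 epimers) | C=CCCCCCCCC[C@]1(C)CC(C)(O)OO1 | intermediate
8 | 1,1-bis(trimethylsilyloxy)ethene | C=C(O[Si](C)(C)C)O[Si](C)(C)C | starting material
9 | 2-[(3R,5R)-5-(dec-9-en-1-yl)-3,5-dimethyl-1,2-dioxolan-3-yl]acetic acid | C=CCCCCCCCC[C@]1(C)C[C@](C)(CC(=O)O)OO1 | intermediate
10 | (E)-pent-2-enal | CC/C=C/C=O | starting material
11 | iodoform | IC(I)I | starting material
12 | (1E,3E)-1-iodohexa-1,3-diene | CC/C=C/C=C/I | intermediate
13 | target: 2-[(3R,5R)-3,5-dimethyl-5-((9E,11E,13E)-hexadeca-9,11,13-trienyl)-1,2-dioxolan-3-yl]acetic acid | CC/C=C/C=C/C=C/CCCCCCCC[C@]1(C)C[C@](C)(CC(=O)O)OO1 | target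

---

**Step count:** 6 steps in total. The longest linear sequence is 5 steps (1 → 3 → 5 → 7 → 9 → 13).

**Three steps most likely to fail**
1. **Step 3 (peroxy-Michael/hemiketalisation).** Competing Weitz–Scheffer epoxidation, or modest ee for a β-Me/β-alkyl enone, are the risks. Fallback: make racemic 7 with H2O2 and catalytic acid, carry it through step 4, and resolve acid 9 (or its methyl ester) by preparative chiral HPLC.
2. **Step 4 (peroxycarbenium trapping).** The C3 epimer ratio may be poor, and the cation may fragment. Fallback: fix the cis relationship with a bridge. Do a [4+2] of singlet oxygen with 1,4-dimethylcyclopentadiene to give the meso 2,3-dioxabicyclo[2.2.1]heptene, then open the alkene bridge and differentiate the two arms by chain elaboration (single-enantiomer control would then need a separate desymmetrisation).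
3. **Step 6 (Heck with peroxide and triene).** The risks are Pd–peroxide reactivity, isomerisation of the alkene, and branched product. Fallback: ozonolyse the terminal alkene of 9 (O3, then Me2S) to the C9 aldehyde, then do a Julia–Kocienski olefination with the (2E,4E)-hepta-2,4-dienyl PT-sulfone.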